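In ring B (CHBr, C(CH3)2, C=CH2) the spiro carbon is flanked by the gem-dimethyl carbon and by the carbon carrying the exocyclic methylene; with oxygen in place of that methylene it is the α-position of a cyclohexanone. The route cuts the bond between the gem-dimethyl carbon and the spiro carbon. The precursor is an open-chain α-allyl β-keto ester ending in an enantioenriched bromohydrin; acid converts the bromohydrin into a bromonium ion that the enol carbon captures, closing ring B and forging two neighbouring quaternary carbons beside the existing CHBr centre in one operation. Ester and allyl carbons then build ring A (C(CH3)Br, CHCl) by metathesis; its halogens follow under substrate control.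

Key step: step 4

Assumption: C2 of the open-chain keto esters 6 and 7 (and of ion 8) is enolisable, is carried as a mixture of epimers and is drawn without configuration; it becomes defined only in step 4.

Step 1
Reactants: 1 prenol (3-methylbut-2-en-1-ol)
Product: 3 [(2R)-3,3-dimethyloxiran-2-yl]methyl 4-methylbenzenesulfonate, via epoxy alcohol 2 (not isolated)
Conditions: Ti(OiPr)4 (cat.), D-(−)-diisopropyl tartrate (cat.), t-BuOOH, 4 Å MS, CH2Cl2, −20 °C; then TsCl, Et3N, DMAP (cat.), −20 to 0 °C
Reagents that add atoms: tert-butyl hydroperoxide, CC(C)(C)OO; 4-toluenesulfonyl chloride, Cc1ccc(cc1)S(Cl)(=O)=O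
Why: Sharpless asymmetric epoxidation of the allylic alcohol, in which the Ti(OiPr)4/D-(−)-tartrate catalyst should deliver oxygen to the enantioface that gives the (R)-epoxide (the only stereocentre carried into the key step), is followed by sulfonylation in the same pot so that the volatile, water-soluble epoxy alcohol 2 need not be isolated.

Step 2
Reactants: 3 [(2R)-3,3-dimethyloxiran-2-yl]methyl 4-methylbenzenesulfonate; 4 ethyl 2-acetylpent-4-enoate (ethyl 2-allylacetoacetate)
Product: 6 ethyl 5-[(2R)-3,3-dimethyloxiran-2-yl]-3-oxo-2-(prop-2-en-1-yl)pentanoate, via dianion 5 (not isolated)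
Conditions: NaH, THF, 0 °C; n-BuLi, 0 °C; then 3, DMPU, −20 °C to rt
Reagents that add atoms: none
Why: Alkylation of a β-keto ester dianion (Weiler type) should take place at the more basic terminal carbon by SN2 displacement of the primary tosylate, because the fully substituted epoxide carbon cannot be attacked, and the epoxide stereocentre is not involved.

Step 3
Reactants: 6 ethyl 5-[(2R)-3,3-dimethyloxiran-2-yl]-3-oxo-2-(prop-2-en-1-yl)pentanoate
Product: 7 ethyl (6S)-6-bromo-7-hydroxy-7-methyl-3-oxo-2-(prop-2-en-1-yl)octanoate
Conditions: Li2NiBr4, THF, 0 °C to rt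
Reagents that add atoms: dilithium tetrabromonickelate Li2NiBr4, [Li+].[Li+].[Ni+2].[Br-].[Br-].[Br-].[Br-]
Why: Nucleophilic SN2 opening of the trisubstituted epoxide by soft bromide under non-acidic conditions should occur at the less substituted carbon with inversion, turning the (R)-epoxide carbon into the (S)-CHBr centre and leaving the tertiary alcohol as the future leaving group, without the ketone oxygen capturing an acid-activated epoxide.

Step 4
Reactants: 7 ethyl (6S)-6-bromo-7-hydroxy-7-methyl-3-oxo-2-(prop-2-en-1-yl)octanoate
Product: 9 ethyl (1S,3S)-3-bromo-2,2-dimethyl-6-oxo-1-(prop-2-en-1-yl)cyclohexane-1-carboxylate, via bromonium ion 8 (not isolated)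
Conditions: TfOH (10 mol %), (CF3)2CHOH, 0 °C to rt, dilute, acid kept on until any enol ether from O-attack is consumed
Reagents that add atoms: none
Why: Proposed new method: TfOH in the strongly ionising, weakly nucleophilic solvent HFIP should remove the tertiary hydroxyl of 7 as water while the neighbouring bromine bridges to the developing cation, so that bromonium ion 8 carries the configuration of the CHBr carbon, and the enol carbon of the keto ester then opens 8 at the C(CH3)2 carbon from the side opposite to bromine, forming the bond between the C(CH3)2 carbon and the ester α-carbon; the closest known reaction types are the Lewis-acid cation–olefin cyclisation terminated by a β-keto ester and the stereospecific bromonium cyclisation triggered by solvolysis of an enantioenriched vicinal bromide/leaving-group pair in HFIP. Only ring B closes, in a six-membered mode that is endo at the bromonium ion (both of its carbons become ring atoms) and endo for the enol C=C (both enol carbons become ring atoms). The CHBr centre is never a reaction site and keeps the configuration from step 3, whereas the new quaternary centre is set by a chair transition state with bromine equatorial in which the chelated enol places the ester (cis to the enol OH) equatorial, hence cis to bromine, and the allyl group axial. The step needs C- instead of O-alkylation and a single diastereomer: attack through oxygen gives a tertiary-alkyl enol ether that should re-ionise under the acid while C–C bond formation is irreversible, the internal hydrogen bond fixes the enol geometry, no electrophilic bromine reagent is present that could brominate the enol or the allyl group, and the allyl alkene cannot reach the cation through an unstrained ring.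

Step 5
Reactants: 9 ethyl (1S,3S)-3-bromo-2,2-dimethyl-6-oxo-1-(prop-2-en-1-yl)cyclohexane-1-carboxylate
Product: 10 (2R,4S)-4-bromo-2-(hydroxymethyl)-3,3-dimethyl-2-(prop-2-en-1-yl)cyclohexan-1-ol (mixture of C1 epimers)
Conditions: LiAlH4, THF, −20 to 0 °C
Reagents that add atoms: none
Why: Hydride reduction of ketone and ester with LiAlH4 at low temperature should leave the neopentyl-type secondary bromide alone, and the new carbinol centre, formed as a mixture, is erased in step 6.

Step 6
Reactants: 10 (2R,4S)-4-bromo-2-(hydroxymethyl)-3,3-dimethyl-2-(prop-2-en-1-yl)cyclohexan-1-ol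
Product: 11 (1R,3S)-3-bromo-2,2-dimethyl-6-oxo-1-(prop-2-en-1-yl)cyclohexane-1-carbaldehyde
Conditions: Dess–Martin periodinane, CH2Cl2, rt
Reagents that add atoms: none
Why: Dess–Martin oxidation of both alcohols under neutral conditions should give the β-keto aldehyde, whose quaternary α-carbon cannot enolise, without retro-aldol cleavage and without touching a stereocentre.

Step 7
Reactants: 11 (1R,3S)-3-bromo-2,2-dimethyl-6-oxo-1-(prop-2-en-1-yl)cyclohexane-1-carbaldehyde; 12 dimethyl (2-oxopropyl)phosphonate
Product: 13 (2S,4S)-4-bromo-3,3-dimethyl-2-[(1E)-3-oxobut-1-en-1-yl]-2-(prop-2-en-1-yl)cyclohexan-1-one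
Conditions: LiCl, i-Pr2NEt, MeCN, rt to 40 °C
Reagents that add atoms: none
Why: Horner–Wadsworth–Emmons olefination under Masamune–Roush conditions should react only at the aldehyde, since the ring ketone is screened by the quaternary carbon, and give the (E)-enone from the stabilised phosphonate, while the weak amine base avoids deformylation and loss of HBr.

Step 8
Reactants: 13 (2S,4S)-4-bromo-3,3-dimethyl-2-[(1E)-3-oxobut-1-en-1-yl]-2-(prop-2-en-1-yl)cyclohexan-1-one
Product: 14 (2R,4S)-4-bromo-3,3-dimethyl-2-(3-oxobutyl)-2-(prop-2-en-1-yl)cyclohexan-1-one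
Conditions: [(Ph3P)CuH]6, H2O, benzene, rt
Reagents that add atoms: none
Why: Copper hydride conjugate reduction (Stryker reduction) should deliver hydride only to the β-carbon of the enone and leave the isolated allyl alkene, the hindered ring ketone and the alkyl bromide unchanged.

Step 9
Reactants: 14 (2R,4S)-4-bromo-3,3-dimethyl-2-(3-oxobutyl)-2-(prop-2-en-1-yl)cyclohexan-1-one
Product: 15 (1S,3S)-1-bromo-2,2-dimethyl-4-methylidene-3-(3-methylbut-3-en-1-yl)-3-(prop-2-en-1-yl)cyclohexane
Conditions: Cp2Ti(CH2)(Cl)AlMe2, pyridine (cat.), THF–toluene, −40 °C to rt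
Reagents that add atoms: Tebbe reagent Cp2Ti(CH2)(Cl)AlMe2, C[Al](C)C[Ti](Cl)(C1C=CC=C1)C1C=CC=C1
Why: Tebbe methylenation, a non-basic carbonyl olefination that also converts hindered ketones, should install in one operation the exocyclic methylene of the target and the 2-propenyl metathesis partner without enolisation or elimination of HBr.

Step 10
Reactants: 15 (1S,3S)-1-bromo-2,2-dimethyl-4-methylidene-3-(3-methylbut-3-en-1-yl)-3-(prop-2-en-1-yl)cyclohexane
Product: 16 (6S,8S)-8-bromo-3,7,7-trimethyl-11-methylidenespiro[5.5]undec-2-ene
Conditions: second-generation Grubbs catalyst RuCl2(=CHPh)(H2IMes)(PCy3) (5 mol %), CH2Cl2, 40 °C, dilute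
Reagents that add atoms: none
Why: Ring-closing metathesis should start at the monosubstituted allyl alkene and close ring A as a six-membered trisubstituted alkene onto the 2-propenyl group, whereas the neopentyl exocyclic methylene could only give a four-membered or a tetrasubstituted five-membered ring and stays out.

Step 11
Reactants: 16 (6S,8S)-8-bromo-3,7,7-trimethyl-11-methylidenespiro[5.5]undec-2-ene
Product: 17 (2S,6S,8S,9R)-2-bromo-8,9-epoxy-1,1,9-trimethyl-5-methylidenespiro[5.5]undecane
Conditions: mCPBA, NaHCO3, CH2Cl2, −20 to 0 °C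
Reagents that add atoms: 3-chloroperoxybenzoic acid, OOC(=O)c1cccc(Cl)c1
Why: Prilezhaev epoxidation should select the more nucleophilic trisubstituted ring alkene and, because the bulky C(CH3)2 carbon sits pseudoequatorial on the spiro carbon and so forces the methylene-bearing carbon pseudoaxial and 1,3-related to the alkene CH (as the angular methyl is in a steroid 2-ene), add to the opposite face, placing the epoxide oxygen syn to the C(CH3)2 carbon.

Step 12
Reactants: 17 (2S,6S,8S,9R)-2-bromo-8,9-epoxy-1,1,9-trimethyl-5-methylidenespiro[5.5]undecane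
Product: 18 (2R,3R,6S,8S)-8-bromo-2-chloro-3,7,7-trimethyl-11-methylidenespiro[5.5]undecan-3-ol
Conditions: Li2CuCl4, THF, rt
Reagents that add atoms: dilithium tetrachlorocuprate Li2CuCl4, [Li+].[Li+].[Cu+2].[Cl-].[Cl-].[Cl-].[Cl-]
Why: Nucleophilic epoxide opening by chloride without strong Lewis acid should attack the secondary carbon with inversion in the trans-diaxial (Fürst–Plattner) sense through the chair that keeps the C(CH3)2 carbon equatorial, so that substitution pattern and ring conformation both point to the axial secondary chloride and axial tertiary alcohol.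

Step 13
Reactants: 18 (2R,3R,6S,8S)-8-bromo-2-chloro-3,7,7-trimethyl-11-methylidenespiro[5.5]undecan-3-ol
Product: 19 (2S,6S,8R,9R)-2,9-dibromo-8-chloro-1,1,9-trimethyl-5-methylidenespiro[5.5]undecane (target CNP0280843.3)
Conditions: Me3SiBr, CH2Cl2, −40 °C, short reaction time, cold aqueous NaHCO3 quench
Reagents that add atoms: bromotrimethylsilane, C[Si](C)(C)Br
Why: Ionising substitution of the tertiary alcohol by bromide (SN1 with neighbouring-group participation) should proceed with retention, because the antiperiplanar axial chlorine shields its own face of the tertiary cation so that bromide enters axially on the face the hydroxyl left, while low temperature and short contact keep the exocyclic alkene from adding HBr.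

Compound list
1 | prenol (3-methylbut-2-en-1-ol) | CC(C)=CCO | starting material
2 | [(2R)-3,3-dimethyloxiran-2-yl]methanol (formed in the flask) | OC[C@H]1OC1(C)C | intermediate
3 | [(2R)-3,3-dimethyloxiran-2-yl]methyl 4-methylbenzenesulfonate | Cc1ccc(cc1)S(=O)(=O)OC[C@H]1OC1(C)C | intermediate
4 | ethyl 2-acetylpent-4-enoate (ethyl 2-allylacetoacetate) | CCOC(=O)C(CC=C)C(C)=O | starting material
5 | sodium lithium dianion of 4 (formed in the flask) | [Na+].[Li+].[CH2-]C(=O)[C-](CC=C)C(=O)OCC | intermediate
6 | ethyl 5-[(2R)-3,3-dimethyloxiran-2-yl]-3-oxo-2-(prop-2-en-1-yl)pentanoate (C2 epimers) | CCOC(=O)C(CC=C)C(=O)CC[C@H]1OC1(C)C | intermediate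
7 | ethyl (6S)-6-bromo-7-hydroxy-7-methyl-3-oxo-2-(prop-2-en-1-yl)octanoate (C2 epimers) | CCOC(=O)C(CC=C)C(=O)CC[C@H](Br)C(C)(C)O | intermediate
8 | bromonium ion from 7, bromine bridging the former CHBr and C(CH3)2 carbons (formed in the flask) | CCOC(=O)C(CC=C)C(=O)CC[C@@H]1[Br+]C1(C)C | intermediate
9 | ethyl (1S,3S)-3-bromo-2,2-dimethyl-6-oxo-1-(prop-2-en-1-yl)cyclohexane-1-carboxylate (ring B; bromine and ester cis, allyl trans to bromine) | O=C1CC[C@H](Br)C(C)(C)[C@]1(CC=C)C(=O)OCC | intermediate
10 | (2R,4S)-4-bromo-2-(hydroxymethyl)-3,3-dimethyl-2-(prop-2-en-1-yl)cyclohexan-1-ol (C1 epimers) | OC1CC[C@H](Br)C(C)(C)[C@]1(CC=C)CO | intermediate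
11 | (1R,3S)-3-bromo-2,2-dimethyl-6-oxo-1-(prop-2-en-1-yl)cyclohexane-1-carbaldehyde | O=C1CC[C@H](Br)C(C)(C)[C@]1(CC=C)C=O | intermediate
12 | dimethyl (2-oxopropyl)phosphonate | COP(=O)(OC)CC(C)=O | starting material
13 | (2S,4S)-4-bromo-3,3-dimethyl-2-[(1E)-3-oxobut-1-en-1-yl]-2-(prop-2-en-1-yl)cyclohexan-1-one | O=C1CC[C@H](Br)C(C)(C)[C@]1(CC=C)/C=C/C(C)=O | intermediate
14 | (2R,4S)-4-bromo-3,3-dimethyl-2-(3-oxobutyl)-2-(prop-2-en-1-yl)cyclohexan-1-one | O=C1CC[C@H](Br)C(C)(C)[C@]1(CC=C)CCC(C)=O | intermediate
15 | (1S,3S)-1-bromo-2,2-dimethyl-4-methylidene-3-(3-methylbut-3-en-1-yl)-3-(prop-2-en-1-yl)cyclohexane | C=C1CC[C@H](Br)C(C)(C)[C@]1(CC=C)CCC(C)=C | intermediate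
16 | (6S,8S)-8-bromo-3,7,7-trimethyl-11-methylidenespiro[5.5]undec-2-ene | C=C1CC[C@H](Br)C(C)(C)[C@]12CCC(C)=CC2 | intermediate
17 | (2S,6S,8S,9R)-2-bromo-8,9-epoxy-1,1,9-trimethyl-5-methylidenespiro[5.5]undecane (epoxide oxygen syn to the C(CH3)2 carbon) | C=C1CC[C@H](Br)C(C)(C)[C@]12CC[C@@]3(C)O[C@H]3C2 | intermediate
18 | (2R,3R,6S,8S)-8-bromo-2-chloro-3,7,7-trimethyl-11-methylidenespiro[5.5]undecan-3-ol (OH and Cl trans-diaxial) | C=C1CC[C@H](Br)C(C)(C)[C@]12CC[C@@](C)(O)[C@H](Cl)C2 | intermediate
19 | (2S,6S,8R,9R)-2,9-dibromo-8-chloro-1,1,9-trimethyl-5-methylidenespiro[5.5]undecane | C=C1CC[C@H](Br)C(C)(C)[C@]12CC[C@@](C)(Br)[C@H](Cl)C2 | target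

Total step count: 13
Longest linear sequence: 13 steps (1 to 19)

Steps most likely to fail

1. Step 4. Capture of the cation at oxygen may fail to revert. Proton loss from the cation may outrun attack by the enol carbon. Bromonium transfer to an alkene may erode the configuration. The chair preference that relays the CHBr configuration to the quaternary carbon may be weaker than assumed. The fallback uses known reaction types and sets out from 4: its dianion 5 is alkylated with prenyl bromide (THF, 0 °C) to give ethyl 7-methyl-3-oxo-2-(prop-2-en-1-yl)oct-6-enoate F1. F1 is then submitted to the established halonium-induced cation–olefin cyclisation with Et2SBr·SbBrCl5 in MeNO2 at −25 °C, where electrophilic bromine adds to the trisubstituted alkene and the keto ester terminates. This should give the racemate, that is 9 together with its enantiomer ethyl (1R,3R)-3-bromo-2,2-dimethyl-6-oxo-1-(prop-2-en-1-yl)cyclohexane-1-carboxylate F2. The enantiomers are separated by preparative chromatography on a chiral stationary phase, and the route is rejoined at 9.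

2. Step 13. Acid set free during the substitution may add to the exocyclic alkene of ring B, or the tertiary cation may lose a proton instead of taking up bromide. The fallback halogenates ring A before the ring B methylene exists and sets out from 14. Wittig methylenation with one equivalent of Ph3P=CH2 (from Ph3PCH3Br and KN(SiMe3)2, THF, −78 to 0 °C) should react only at the unhindered methyl ketone and give 4-bromo-3,3-dimethyl-2-(3-methylbut-3-en-1-yl)-2-(prop-2-en-1-yl)cyclohexan-1-one F3. Ring-closing metathesis as in step 10 gives 4-bromo-5,5,9-trimethylspiro[5.5]undec-8-en-1-one F4. Epoxidation as in step 11 gives 4-bromo-8,9-epoxy-5,5,9-trimethylspiro[5.5]undecan-1-one F5. Chloride opening as in step 12 gives 4-bromo-8-chloro-9-hydroxy-5,5,9-trimethylspiro[5.5]undecan-1-one F6. Me3SiBr then gives 4,9-dibromo-8-chloro-5,5,9-trimethylspiro[5.5]undecan-1-one F7 with no acid-sensitive alkene present. Methylenation of the remaining ketone with Cp2Ti(CH2)(Cl)AlMe2 and pyridine (THF, −40 to 0 °C) returns to the route at 19.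

3. Step 7. Addition of the phosphonate anion to the doubly neopentyl aldehyde may be slow, so that base-induced deformylation (retro-Claisen cleavage) or loss of HBr overtakes olefination. The fallback forms the same C=C bond by Lewis-acid aldol addition and elimination and sets out from 11. Mukaiyama aldol addition of 2-(trimethylsilyloxy)propene with BF3·OEt2 (CH2Cl2, −78 °C) should give 4-bromo-2-(1-hydroxy-3-oxobutyl)-3,3-dimethyl-2-(prop-2-en-1-yl)cyclohexan-1-one F8 as a mixture of carbinol epimers. MsCl and Et3N convert it into the methanesulfonate of that alcohol F9. DBU then effects E1cB elimination towards the only acidic CH2, and the route is rejoined at 13.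

Further compounds
F1 | step 4 | ethyl 7-methyl-3-oxo-2-(prop-2-en-1-yl)oct-6-enoate | CCOC(=O)C(CC=C)C(=O)CCC=C(C)C
F2 | step 4 | ethyl (1R,3R)-3-bromo-2,2-dimethyl-6-oxo-1-(prop-2-en-1-yl)cyclohexane-1-carboxylate (enantiomer of 9) | O=C1CC[C@@H](Br)C(C)(C)[C@@]1(CC=C)C(=O)OCC
F3 | step 13 | 4-bromo-3,3-dimethyl-2-(3-methylbut-3-en-1-yl)-2-(prop-2-en-1-yl)cyclohexan-1-one (ring B ketone analogue of 15) | O=C1CC[C@H](Br)C(C)(C)[C@]1(CC=C)CCC(C)=C
F4 | step 13 | 4-bromo-5,5,9-trimethylspiro[5.5]undec-8-en-1-one (ring B ketone analogue of 16) | O=C1CC[C@H](Br)C(C)(C)[C@]12CCC(C)=CC2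
F5 | step 13 | 4-bromo-8,9-epoxy-5,5,9-trimethylspiro[5.5]undecan-1-one (ring B ketone analogue of 17) | O=C1CC[C@H](Br)C(C)(C)[C@]12CC[C@@]3(C)O[C@H]3C2
F6 | step 13 | 4-bromo-8-chloro-9-hydroxy-5,5,9-trimethylspiro[5.5]undecan-1-one (ring B ketone analogue of 18) | O=C1CC[C@H](Br)C(C)(C)[C@]12CC[C@@](C)(O)[C@H](Cl)C2
F7 | step 13 | 4,9-dibromo-8-chloro-5,5,9-trimethylspiro[5.5]undecan-1-one (ring B ketone analogue of 19) | O=C1CC[C@H](Br)C(C)(C)[C@]12CC[C@@](C)(Br)[C@H](Cl)C2
F8 | step 7 | 4-bromo-2-(1-hydroxy-3-oxobutyl)-3,3-dimethyl-2-(prop-2-en-1-yl)cyclohexan-1-one (carbinol epimers) | O=C1CC[C@H](Br)C(C)(C)[C@]1(CC=C)C(O)CC(C)=O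
F9 | step 7 | methanesulfonate of F8 | O=C1CC[C@H](Br)C(C)(C)[C@]1(CC=C)C(OS(C)(=O)=O)CC(C)=O
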